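The retrosynthesis and forward order below use this numbering: ring C1 (alkenyl), C2 (H), C3 (OH), C4 (CH3), C5 (H), C6 (O-isobutyrate); side chain C7 on C1, C8 (=CH2), C9 (CH2-O-benzoyl).
Enabling feature: C7 carries two one-carbon arms, C8 and C9, that differ only in where the double bond and the oxygen sit. Joined by a C8-C9 bond they form a cyclopropanol on C7, which then has the oxidation level of a carboxyl carbon on C1 of the benzene ring.
Cuts, in retrosynthetic order: O-Si at C3, acyl-O at C6, C9-O (benzoate), C9-Br with re-formation of C8-C9 (allyl back to cyclopropyl), then C7-C8 and C7-C9 together (cyclopropanol back to methyl ester plus EtMgBr), and last C3-O.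
Forward: the benzene ring is bought as 4-methylsalicylic acid, C3-O is added para to the phenol, and the two phenols are told apart by the hydrogen bond from the C6 hydroxyl to the ester. The cyclopropane, the only ring made, arises in step 5 and is opened in step 6; benzoate and then isobutyrate are attached, and the C3 silyl group leaves last.
Stereochemistry: the target has no stereocentre and no configurable double bond, and the equivalence of C8 and C9 removes any regiochemical question in the opening.

Key step: step 5

Remark: locants in compound names count from the ring carbon that bears the carboxyl or side-chain carbon, so position 2 in a name is C6 and position 5 is C3 of the numbering above.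

Step 1
Reactants: 1 4-methylsalicylic acid
Product: 3 2,5-dihydroxy-4-methylbenzoic acid, via aryl sulfate monoester 2 (not isolated)
Conditions: K2S2O8, aq NaOH, 5 °C to rt; acidify, extract unreacted 1; then aq HCl, 95 °C
Reagents that add atoms: K2S2O8, [K+].[K+].[O-]S(=O)(=O)OOS(=O)(=O)[O-]
Why: Elbs persulfate oxidation, in which the phenoxide of 1 attacks a peroxide oxygen of peroxodisulfate through the carbon para to its oxygen (C3, the only free para site) and hot acid then cleaves the S-O bond of sulfate 2, so the regiochemistry is unambiguous even though conversion in this reaction type is usually modest and unreacted 1 has to be recycled.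

Step 2
Reactants: 3 2,5-dihydroxy-4-methylbenzoic acid
Product: 4 methyl 2,5-dihydroxy-4-methylbenzoate
Conditions: MeOH, H2SO4 (cat.), reflux, N2
Reagents that add atoms: methanol, CO
Why: Fischer esterification, in which neither phenol competes with methanol as nucleophile and which sets up the hydrogen bond between the C6 hydroxyl and the ester carbonyl that the next step exploits.

Step 3
Reactants: 4 methyl 2,5-dihydroxy-4-methylbenzoate
Product: 5 methyl 2-hydroxy-4-methyl-5-(triisopropylsilyloxy)benzoate
Conditions: TIPSCl (1.05 equiv), imidazole, DMF, 0 °C to rt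
Reagents that add atoms: triisopropylsilyl chloride, CC(C)[Si](Cl)(C(C)C)C(C)C
Why: Chemoselective O-silylation with a silyl chloride and imidazole, where the C6 hydroxyl is locked in a six-membered hydrogen bond to the ester and crowded by it so the bulky chloride should take the free C3 hydroxyl, and where TIPS is preferred to TBS because aryl TBS ethers are eroded by the alkoxides of step 5 and by carboxylate in DMF in step 7.

Step 4
Reactants: 5 methyl 2-hydroxy-4-methyl-5-(triisopropylsilyloxy)benzoate
Product: 6 methyl 2-(methoxymethoxy)-4-methyl-5-(triisopropylsilyloxy)benzoate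
Conditions: MOMCl, iPr2NEt, CH2Cl2, 0 °C to reflux
Reagents that add atoms: chloromethyl methyl ether, COCCl
Why: O-alkylation of a phenol with a highly reactive alpha-chloro ether (Williamson type), which overcomes the low nucleophilicity of the chelated hydroxyl and leaves a small, base-stable acetal beside the ester.

Step 5
Reactants: 6 methyl 2-(methoxymethoxy)-4-methyl-5-(triisopropylsilyloxy)benzoate; 7 ethylmagnesium bromide
Product: 9 1-[2-(methoxymethoxy)-4-methyl-5-(triisopropylsilyloxy)phenyl]cyclopropan-1-ol, via beta-titanio ketone 8 (not isolated)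
Conditions: Ti(OiPr)4 (30 mol %), 7 (3 equiv, added over 2 h), Et2O-THF, 0 °C to rt; aq NH4Cl
Reagents that add atoms: ethylmagnesium bromide 7, CC[Mg]Br
Why: Two equivalents of 7 alkylate Ti(OiPr)4 to Et2Ti(OiPr)2, which loses ethane by beta-hydride abstraction and leaves the titanacyclopropane (iPrO)2Ti(CH2CH2), a 1,2-dicarbanion equivalent that can also be read as an ethylene complex of divalent titanium. One Ti-C bond adds to the ester carbonyl of 6 (C7-C8) with transfer of methoxide to titanium, which gives the beta-titanio ketone 8, and the remaining Ti-C bond then attacks that ketone in a 3-exo-trig closure (C7-C9) to give the alkoxide of 9, which further 7 releases so that titanium turns over. This is the Kulinkovich cyclopropanation of esters, well established for methyl benzoates including ortho-alkoxy ones. No stereocentre arises because C7 ends up with two identical CH2 arms. The step needs chemoselectivity for the titanium-mediated double C-C bond formation over plain 1,2-addition of the Grignard reagent and over protonolysis, and this is secured because 6 has a single ester, both phenols are capped as base-stable ethers without acidic hydrogen, and slow addition keeps free 7 scarce. The small MOM group next to the ester keeps the carbonyl accessible and, being an alkyl acetal, cannot migrate to the new alkoxide as an ortho silyl group could.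

Step 6
Reactants: 9 1-[2-(methoxymethoxy)-4-methyl-5-(triisopropylsilyloxy)phenyl]cyclopropan-1-ol
Product: 11 2-[2-(methoxymethoxy)-4-methyl-5-(triisopropylsilyloxy)phenyl]prop-2-en-1-yl bromide, via cyclopropyl mesylate 10 (not isolated)
Conditions: MsCl, Et3N, Et2O, -10 °C, filter; then MgBr2·OEt2, Et2O-CH2Cl2, 0 °C to rt
Reagents that add atoms: methanesulfonyl chloride, CS(=O)(=O)Cl (held only in 10); MgBr2·OEt2, Br[Mg]Br.CCOCC (bromine)
Why: Mesylation of the tertiary cyclopropanol through sulfene followed by the known magnesium-halide-promoted cyclopropyl-to-allyl rearrangement of cyclopropyl sulfonates, in which ionisation, pushed by the ortho-oxygenated and para-methylated aryl group, runs in concert with disrotatory cleavage of C8-C9 and, because C8 and C9 are equivalent, bromide capture at either end gives the same bromide.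

Step 7
Reactants: 11 2-[2-(methoxymethoxy)-4-methyl-5-(triisopropylsilyloxy)phenyl]prop-2-en-1-yl bromide; 12 sodium benzoate
Product: 13 2-[2-(methoxymethoxy)-4-methyl-5-(triisopropylsilyloxy)phenyl]prop-2-en-1-yl benzoate
Conditions: crude 11, NaO2CPh (1.5 equiv), DMF, rt
Reagents that add atoms: sodium benzoate 12, [Na+].[O-]C(=O)c1ccccc1
Why: SN2 displacement of a primary allylic bromide by a carboxylate, fast at room temperature, with the SN2' pathway degenerate and the TIPS ether and MOM acetal inert to benzoate.

Step 8
Reactants: 13 2-[2-(methoxymethoxy)-4-methyl-5-(triisopropylsilyloxy)phenyl]prop-2-en-1-yl benzoate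
Product: 15 2-[2-hydroxy-4-methyl-5-(triisopropylsilyloxy)phenyl]prop-2-en-1-yl benzoate, via aryl trimethylsilyl ether 14 (not isolated)
Conditions: TMSOTf (2 equiv), 2,2'-bipyridyl (3 equiv), MeCN, 0 °C to rt; then H2O, rt
Reagents that add atoms: trimethylsilyl trifluoromethanesulfonate, C[Si](C)(C)OS(=O)(=O)C(F)(F)F (silyl group held only in 14)
Why: Silylative cleavage of an aromatic MOM ether by TMSOTf buffered with 2,2'-bipyridyl, a known non-acidic method that passes the methoxymethyl group to the pyridine nitrogen and leaves silyl ether 14 for hydrolysis by water, so that the acid-sensitive 1,1-disubstituted styrene, the allylic benzoate and the aryl TIPS ether never meet a Bronsted acid.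

Step 9
Reactants: 15 2-[2-hydroxy-4-methyl-5-(triisopropylsilyloxy)phenyl]prop-2-en-1-yl benzoate; 16 isobutyryl chloride
Product: 17 2-[2-(isobutyryloxy)-4-methyl-5-(triisopropylsilyloxy)phenyl]prop-2-en-1-yl benzoate
Conditions: iPrCOCl, Et3N, DMAP (cat.), CH2Cl2, 0 °C
Reagents that add atoms: isobutyryl chloride 16, CC(C)C(=O)Cl
Why: DMAP-catalysed acylation of a phenol with an acid chloride, quick enough at 0 °C to outrun benzoyl migration or attack of the phenoxide on C9, and unambiguous because the C6 hydroxyl is the only free hydroxyl.

Step 10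
Reactants: 17 2-[2-(isobutyryloxy)-4-methyl-5-(triisopropylsilyloxy)phenyl]prop-2-en-1-yl benzoate
Product: 18 2-[5-hydroxy-2-(isobutyryloxy)-4-methylphenyl]prop-2-en-1-yl benzoate (CNP0245407.0)
Conditions: Bu4NF, AcOH (1:1), THF, 0 °C
Reagents that add atoms: none
Why: Fluoride-induced cleavage of an aryl silyl ether driven by the Si-F bond, with acetic acid protonating the phenoxide as it forms so that neither the aryl isobutyrate nor the allylic benzoate is transacylated.

Compound list
1 | 4-methylsalicylic acid (2-hydroxy-4-methylbenzoic acid) | Cc1ccc(C(=O)O)c(O)c1 | starting material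
2 | potassium 5-carboxy-4-hydroxy-2-methylphenyl sulfate | Cc1cc(O)c(C(=O)O)cc1OS(=O)(=O)[O-].[K+] | intermediate
3 | 2,5-dihydroxy-4-methylbenzoic acid | Cc1cc(O)c(C(=O)O)cc1O | intermediate
4 | methyl 2,5-dihydroxy-4-methylbenzoate | COC(=O)c1cc(O)c(C)cc1O | intermediate
5 | methyl 2-hydroxy-4-methyl-5-(triisopropylsilyloxy)benzoate | COC(=O)c1cc(O[Si](C(C)C)(C(C)C)C(C)C)c(C)cc1O | intermediate
6 | methyl 2-(methoxymethoxy)-4-methyl-5-(triisopropylsilyloxy)benzoate | COC(=O)c1cc(O[Si](C(C)C)(C(C)C)C(C)C)c(C)cc1OCOC | intermediate
7 | ethylmagnesium bromide | CC[Mg]Br | starting material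
8 | {3-[2-(methoxymethoxy)-4-methyl-5-(triisopropylsilyloxy)phenyl]-3-oxopropyl}Ti(OiPr)2(OMe) | COCOc1cc(C)c(O[Si](C(C)C)(C(C)C)C(C)C)cc1C(=O)CC[Ti](OC)(OC(C)C)OC(C)C | intermediate
9 | 1-[2-(methoxymethoxy)-4-methyl-5-(triisopropylsilyloxy)phenyl]cyclopropan-1-ol | OC1(CC1)c1cc(O[Si](C(C)C)(C(C)C)C(C)C)c(C)cc1OCOC | intermediate
10 | 1-[2-(methoxymethoxy)-4-methyl-5-(triisopropylsilyloxy)phenyl]cyclopropyl methanesulfonate | CS(=O)(=O)OC1(CC1)c1cc(O[Si](C(C)C)(C(C)C)C(C)C)c(C)cc1OCOC | intermediate
11 | 2-[2-(methoxymethoxy)-4-methyl-5-(triisopropylsilyloxy)phenyl]prop-2-en-1-yl bromide | C=C(CBr)c1cc(O[Si](C(C)C)(C(C)C)C(C)C)c(C)cc1OCOC | intermediate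
12 | sodium benzoate | [Na+].[O-]C(=O)c1ccccc1 | starting material
13 | 2-[2-(methoxymethoxy)-4-methyl-5-(triisopropylsilyloxy)phenyl]prop-2-en-1-yl benzoate | C=C(COC(=O)c1ccccc1)c1cc(O[Si](C(C)C)(C(C)C)C(C)C)c(C)cc1OCOC | intermediate
14 | 2-[4-methyl-5-(triisopropylsilyloxy)-2-(trimethylsilyloxy)phenyl]prop-2-en-1-yl benzoate | C=C(COC(=O)c1ccccc1)c1cc(O[Si](C(C)C)(C(C)C)C(C)C)c(C)cc1O[Si](C)(C)C | intermediate
15 | 2-[2-hydroxy-4-methyl-5-(triisopropylsilyloxy)phenyl]prop-2-en-1-yl benzoate | C=C(COC(=O)c1ccccc1)c1cc(O[Si](C(C)C)(C(C)C)C(C)C)c(C)cc1O | intermediate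
16 | isobutyryl chloride | CC(C)C(=O)Cl | starting material
17 | 2-[2-(isobutyryloxy)-4-methyl-5-(triisopropylsilyloxy)phenyl]prop-2-en-1-yl benzoate | C=C(COC(=O)c1ccccc1)c1cc(O[Si](C(C)C)(C(C)C)C(C)C)c(C)cc1OC(=O)C(C)C | intermediate
18 | 2-[5-hydroxy-2-(isobutyryloxy)-4-methylphenyl]prop-2-en-1-yl benzoate (CNP0245407.0) | C=C(COC(=O)c1ccccc1)c1cc(O)c(C)cc1OC(=O)C(C)C | target

Total step count: 10. Longest linear sequence: 10 steps, from 1 to 18.

Steps most likely to fail

Step 6. The electron-rich mesylate may ionise before the magnesium salt is present. The Lewis acid may also strip the MOM acetal, after which the freed C6 oxygen would close onto C9 in place of bromide capture. The fallback drops both the Lewis acid and the halide relay. It sets out from mesylate 10, made from 9 at -20 °C as in step 6. The cold solution is run into sodium benzoate 12 and benzoic acid in DMF and allowed to warm. Buffered solvolysis of 1-arylcyclopropyl sulfonates to 2-arylallyl esters is a classical reaction type. A high concentration of carboxylate should capture C8 or C9 while the acetal stays intact. The sequence comes back to the route at 13, step 7 falls away, and no new compound is made (F0).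

Step 5. Carbotitanation of the ortho-substituted, electron-rich ester may be sluggish, so that plain Grignard addition or reduction of the ester overtakes cyclopropanation. The fallback builds the same cyclopropanol from one-carbon units and sets out from 6.
- MeNH(OMe)·HCl with iPrMgCl in THF should give N-methoxy-2-(methoxymethoxy)-N,4-dimethyl-5-(triisopropylsilyloxy)benzamide F1.
- MeMgBr should turn this into 1-[2-(methoxymethoxy)-4-methyl-5-(triisopropylsilyloxy)phenyl]ethan-1-one F2.
- LDA then TMSCl at -78 °C should give 1-[2-(methoxymethoxy)-4-methyl-5-(triisopropylsilyloxy)phenyl]-1-(trimethylsilyloxy)ethene F3.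
- Simmons-Smith cyclopropanation with Et2Zn and CH2I2 should give 1-[2-(methoxymethoxy)-4-methyl-5-(triisopropylsilyloxy)phenyl]-1-(trimethylsilyloxy)cyclopropane F4.
- Methanolysis of the labile trimethylsilyl ether (MeOH, catalytic citric acid), which leaves the aryl TIPS ether alone, brings the sequence back to the route at 9.

Step 1. Conversion may stay low, the hydroquinone product may be over-oxidised to dark polymeric material, and the polar acid may be hard to extract. The fallback introduces the C3 oxygen by halogenation, borylation and oxidation. It sets out from 1.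
- Fischer esterification should give methyl 2-hydroxy-4-methylbenzoate F5.
- NBS in MeCN should brominate para to the hydroxyl and ortho to the methyl group to give methyl 5-bromo-2-hydroxy-4-methylbenzoate F6.
- MOMCl and iPr2NEt should give methyl 5-bromo-2-(methoxymethoxy)-4-methylbenzoate F7.
- Miyaura borylation (B2pin2, PdCl2(dppf), KOAc, dioxane, 90 °C) should give methyl 2-(methoxymethoxy)-4-methyl-5-(4,4,5,5-tetramethyl-1,3,2-dioxaborolan-2-yl)benzoate F8.
- Oxidation with NaBO3·4H2O in THF-H2O should give methyl 5-hydroxy-2-(methoxymethoxy)-4-methylbenzoate F9.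
- Silylation with TIPSCl and imidazole brings the sequence back to the route at 6.

In this sequence the two oxygens are told apart by the order in which they are introduced.

Further compounds
F0 | step 6 | none | none
F1 | step 5 | N-methoxy-2-(methoxymethoxy)-N,4-dimethyl-5-(triisopropylsilyloxy)benzamide | CON(C)C(=O)c1cc(O[Si](C(C)C)(C(C)C)C(C)C)c(C)cc1OCOC
F2 | step 5 | 1-[2-(methoxymethoxy)-4-methyl-5-(triisopropylsilyloxy)phenyl]ethan-1-one | CC(=O)c1cc(O[Si](C(C)C)(C(C)C)C(C)C)c(C)cc1OCOC
F3 | step 5 | 1-[2-(methoxymethoxy)-4-methyl-5-(triisopropylsilyloxy)phenyl]-1-(trimethylsilyloxy)ethene | C=C(O[Si](C)(C)C)c1cc(O[Si](C(C)C)(C(C)C)C(C)C)c(C)cc1OCOC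
F4 | step 5 | 1-[2-(methoxymethoxy)-4-methyl-5-(triisopropylsilyloxy)phenyl]-1-(trimethylsilyloxy)cyclopropane | C[Si](C)(C)OC1(CC1)c1cc(O[Si](C(C)C)(C(C)C)C(C)C)c(C)cc1OCOC
F5 | step 1 | methyl 2-hydroxy-4-methylbenzoate | COC(=O)c1ccc(C)cc1O
F6 | step 1 | methyl 5-bromo-2-hydroxy-4-methylbenzoate | COC(=O)c1cc(Br)c(C)cc1O
F7 | step 1 | methyl 5-bromo-2-(methoxymethoxy)-4-methylbenzoate | COC(=O)c1cc(Br)c(C)cc1OCOC
F8 | step 1 | methyl 2-(methoxymethoxy)-4-methyl-5-(4,4,5,5-tetramethyl-1,3,2-dioxaborolan-2-yl)benzoate | COC(=O)c1cc(B2OC(C)(C)C(C)(C)O2)c(C)cc1OCOC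
F9 | step 1 | methyl 5-hydroxy-2-(methoxymethoxy)-4-methylbenzoate | COC(=O)c1cc(O)c(C)cc1OCOC
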